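## Retrosynthetic overview

1. The last step is hydrogenolysis of three benzyl ethers. Before it, the oxolane is closed (C7–O bond) from a 1,4-diol through the ring B benzylic cation, which fixes 7S trans to C8.
2. The tetraol comes from a single LiBH4 reduction of a lactone-imide. The threo side chain of ring A (C7''–C8'' bond) comes from an Evans syn aldol of the ring B aryloxyacetyl imide with O-benzylvanillin.
3. C8' and the ring C aryl–C7' bond come from rhodium 1,4-addition of an arylboronic acid to an α-methylene lactone, with face-selective protonation.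
4. The key bond is C7–C8. It joins the aldehyde carbon of a vanillin-derived imide to the β-carbon of an acrylate, which is made nucleophilic as a 2-(methoxycarbonyl)allylchromium (ester homoenolate equivalent) under asymmetric chromium catalysis. The bromide comes from a Baylis–Hillman adduct.
5. Ring order: γ-butyrolactone (step 4), opened (step 7), oxolane (step 8). All aromatic rings are bought.

Numbering used: ring B unit is C7–C9, ring C unit is C7'–C9', ring A unit is C7''–C9''; the target is (7S,8R,8'R,7''S,8''S), that is 7,8-trans, 8,8'-cis and threo.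

Assumption: the (R,R)-ligand of step 4 is taken to expose the Re face of the aldehyde; if the sense is the opposite, the (S,S)-ligand is used with no other change.

## Route

Step 1
Reactants: 1 methyl acrylate; 2 (benzyloxy)acetaldehyde
Product: 3 methyl 2-[2-(benzyloxy)-1-hydroxyethyl]prop-2-enoate (racemic)
Conditions: DABCO (0.5 equiv), 1,4-dioxane/H2O 1:1, rt, 24 h
Reagents that add atoms: none
Why: Morita–Baylis–Hillman reaction, in which DABCO adds to the acrylate and the zwitterionic enolate attacks the activated α-alkoxy aldehyde, and the racemic carbinol centre does not matter because step 2 erases it.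

Step 2
Reactants: 3 methyl 2-[2-(benzyloxy)-1-hydroxyethyl]prop-2-enoate
Product: 4 methyl (Z)-4-(benzyloxy)-2-(bromomethyl)but-2-enoate
Conditions: PBr3 (0.4 equiv), Et2O, 0 °C, 1 h
Reagents that add atoms: phosphorus tribromide, BrP(Br)Br
Why: SN2' bromination of a Baylis–Hillman alcohol, in which bromide attacks the terminal methylene of the activated phosphite ester with allylic transposition and allylic strain places CH2OBn trans to the ester, giving the Z bromide while the benzyl ether survives at 0 °C.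

Step 3
Reactants: 5 (4-formyl-2-methoxyphenoxy)acetic acid; 6 (R)-4-benzyl-1,3-oxazolidin-2-one
Product: 8 (R)-4-benzyl-3-[(4-formyl-2-methoxyphenoxy)acetyl]-1,3-oxazolidin-2-one, via mixed pivalic anhydride 7 (not isolated)
Conditions: PivCl (1.05 equiv), Et3N (2.5 equiv), THF, −20 °C; then 6, LiCl (1.1 equiv), −20 °C to rt
Reagents that add atoms: pivaloyl chloride, CC(C)(C)C(=O)Cl (its atoms are found only in 7)
Why: Mixed-anhydride N-acylation of an oxazolidinone (LiCl/Et3N variant), in which the hindered pivaloyl carbonyl steers the nitrogen to the aryloxyacetyl carbonyl, the aryl aldehyde is inert and the auxiliary stereocentre is bought.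

Step 4 (key step)
Reactants: 4 methyl (Z)-4-(benzyloxy)-2-(bromomethyl)but-2-enoate (1.5 equiv); 8 (R)-4-benzyl-3-[(4-formyl-2-methoxyphenoxy)acetyl]-1,3-oxazolidin-2-one
Product: 12 cis-α-methylene-γ-butyrolactone imide (7R,8R), via allylchromium species 9 (not isolated), via syn silyl ether 10 (not isolated), via syn hydroxy ester 11 (not isolated)
Conditions: CrCl2 (10 mol %), (R,R)-1,8-bis(4-isopropyl-4,5-dihydrooxazol-2-yl)-3,6-diphenyl-9H-carbazole (12 mol %), iPr2NEt (30 mol %), Mn powder (2 equiv), TMSCl (2 equiv), THF, 0 °C to rt; then 0.5 M aq HCl/THF, 0 °C; then PPTS (10 mol %), CH2Cl2, rt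
Reagents that add atoms: chlorotrimethylsilane, C[Si](C)(C)Cl (silicon only in 10); CrCl2, Cl[Cr]Cl (chromium only in 9)
Why: Proposed new method: this extends the catalytic asymmetric Nozaki–Hiyama–Kishi 2-(alkoxycarbonyl)allylation/lactonisation (Dreiding–Schmidt type, closest known for unsubstituted 2-(bromomethyl)acrylates, with racemic chromium, zinc or indium versions for γ-substituted ones) to bromide 4, where two one-electron reductions by divalent chromium turn the normally electrophilic acrylate β-carbon into the nucleophilic γ-terminus of allylchromium 9 (an ester homoenolate equivalent), which attacks the equally electrophilic aldehyde carbon of 8 through a chair transition state with CH2OBn trans to the ester and hence axial (syn adduct, cis lactone), while the C2-symmetric ligand exposes the Re face of the aldehyde, so that C8 is set as R and C7 provisionally as R.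

Step 5
Reactants: 12 cis-α-methylene-γ-butyrolactone imide (7R,8R); 13 [4-(benzyloxy)-3-methoxyphenyl]boronic acid (1.5 equiv)
Product: 14 all-cis α-benzyl lactone imide (7R,8R,8'R)
Conditions: [Rh(cod)OH]2 (2.5 mol %), 1,4-dioxane/H2O 10:1, 30 °C
Reagents that add atoms: none
Why: Rhodium-catalysed 1,4-addition of an arylboronic acid with diastereoselective protonation, in which aryl-rhodium adds to the exocyclic methylene and water protonates the oxa-π-allyl rhodium enolate on the open face opposite the cis aryl and CH2OBn groups, pushing the new benzyl group onto their face and setting C8' as R, while the base-free medium spares the imide and avoids epimerisation.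

Step 6
Reactants: 14 all-cis α-benzyl lactone imide (7R,8R,8'R); 15 4-(benzyloxy)-3-methoxybenzaldehyde (1.3 equiv)
Product: 18 syn aldol adduct with a (2R,3S)-2-aryloxy-3-hydroxy-3-arylpropanoyl imide, via Z boron enolate 16 (not isolated), via boron aldolate 17 (not isolated)
Conditions: Bu2BOTf (1.3 equiv), iPr2NEt (1.5 equiv), CH2Cl2, −78 to 0 °C; 15, −78 to 0 °C; pH 7 buffer, MeOH, 30% H2O2, 0 °C
Reagents that add atoms: dibutylboron triflate, CCCCB(CCCC)OS(=O)(=O)C(F)(F)F (boron only in 16 and 17)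
Why: Evans syn glycolate aldol, in which soft enolisation touches only the chelating α-aryloxy imide (not the α-branched lactone) to give Z enolate 16, which reacts through a Zimmerman–Traxler chair on the face away from the auxiliary benzyl group, so the (R)-auxiliary gives the (2R,3S)-syn adduct that becomes threo (7''S,8''S).

Step 7
Reactants: 18 syn aldol adduct
Product: 19 tetraol (7R,8R,8'R,7''S,8''S) with free C7, C9', C7'' and C9'' hydroxyls
Conditions: LiBH4 (6 equiv), MeOH (6 equiv), THF, 0 °C to rt; aqueous work-up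
Reagents that add atoms: none
Why: Hydride reduction with LiBH4/MeOH, which cleaves the imide reductively to the C9'' primary alcohol and opens the lactone to the C7/C9' 1,4-diol in one operation, touches no stereocentre and is mild enough to avoid retro-aldol and α-epimerisation.

Step 8
Reactants: 19 tetraol
Product: 20 tri-O-benzyl ether of the target (7S,8R,8'R,7''S,8''S)
Conditions: camphorsulfonic acid (10 mol %), CH2Cl2 (0.01 M), 0 °C, 30–60 min; Et3N quench
Reagents that add atoms: none
Why: Brønsted-acid-catalysed dehydrative SN1 etherification, in which only C7–OH ionises because its p-alkoxybenzyl cation lacks the β-aryloxy group that retards ionisation at C7'', and ring closure by C9'–OH onto the planar cation occurs anti to the C8 substituent, giving the 7,8-trans oxolane (7S), which is also the thermodynamic isomer.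

Step 9
Reactants: 20 tri-O-benzyl ether of the target
Product: 21 target CNP0226724.1
Conditions: H2 (1 atm), 10% Pd/C, EtOAc/EtOH 1:1, rt, stopped at full debenzylation
Reagents that add atoms: none
Why: Catalytic hydrogenolysis, in which the two phenolic and the one primary benzyl ether are cleaved under neutral conditions faster than the secondary benzylic C7–O and C7''–O bonds, so no stereocentre is affected.

## Compound list

1 | methyl acrylate | C=CC(=O)OC | starting material
2 | (benzyloxy)acetaldehyde | O=CCOCc1ccccc1 | starting material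
3 | methyl 2-[2-(benzyloxy)-1-hydroxyethyl]prop-2-enoate (racemic) | C=C(C(=O)OC)C(O)COCc1ccccc1 | intermediate
4 | methyl (Z)-4-(benzyloxy)-2-(bromomethyl)but-2-enoate | COC(=O)/C(CBr)=C/COCc1ccccc1 | intermediate
5 | (4-formyl-2-methoxyphenoxy)acetic acid | COc1cc(C=O)ccc1OCC(=O)O | starting material
6 | (R)-4-benzyl-1,3-oxazolidin-2-one | O=C1N[C@H](Cc2ccccc2)CO1 | starting material
7 | (4-formyl-2-methoxyphenoxy)acetic pivalic anhydride | COc1cc(C=O)ccc1OCC(=O)OC(=O)C(C)(C)C | intermediate
8 | (R)-4-benzyl-3-[(4-formyl-2-methoxyphenoxy)acetyl]-1,3-oxazolidin-2-one | COc1cc(C=O)ccc1OCC(=O)N1[C@H](Cc2ccccc2)COC1=O | intermediate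
9 | (Z)-[4-(benzyloxy)-2-(methoxycarbonyl)but-2-en-1-yl]chromium dichloride (trivalent chromium; chiral ligand left out of the SMILES) | COC(=O)/C(C[Cr](Cl)Cl)=C/COCc1ccccc1 | intermediate
10 | methyl (3R,4R)-3-[(benzyloxy)methyl]-4-(3-methoxy-4-{2-oxo-2-[(R)-4-benzyl-2-oxo-1,3-oxazolidin-3-yl]ethoxy}phenyl)-2-methylidene-4-[(trimethylsilyl)oxy]butanoate | C=C(C(=O)OC)[C@H](COCc1ccccc1)[C@@H](O[Si](C)(C)C)c1ccc(OCC(=O)N2[C@H](Cc3ccccc3)COC2=O)c(OC)c1 | intermediate
11 | methyl (3R,4R)-3-[(benzyloxy)methyl]-4-hydroxy-4-(3-methoxy-4-{2-oxo-2-[(R)-4-benzyl-2-oxo-1,3-oxazolidin-3-yl]ethoxy}phenyl)-2-methylidenebutanoate | C=C(C(=O)OC)[C@H](COCc1ccccc1)[C@@H](O)c1ccc(OCC(=O)N2[C@H](Cc3ccccc3)COC2=O)c(OC)c1 | intermediate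
12 | (R)-4-benzyl-3-[(4-{(2R,3R)-3-[(benzyloxy)methyl]-4-methylidene-5-oxooxolan-2-yl}-2-methoxyphenoxy)acetyl]-1,3-oxazolidin-2-one | C=C1C(=O)O[C@@H](c2ccc(OCC(=O)N3[C@H](Cc4ccccc4)COC3=O)c(OC)c2)[C@H]1COCc1ccccc1 | intermediate
13 | [4-(benzyloxy)-3-methoxyphenyl]boronic acid | COc1cc(B(O)O)ccc1OCc1ccccc1 | starting material
14 | (R)-4-benzyl-3-[(4-{(2R,3R,4R)-4-[4-(benzyloxy)-3-methoxybenzyl]-3-[(benzyloxy)methyl]-5-oxooxolan-2-yl}-2-methoxyphenoxy)acetyl]-1,3-oxazolidin-2-one | COc1cc(C[C@H]2C(=O)O[C@@H](c3ccc(OCC(=O)N4[C@H](Cc5ccccc5)COC4=O)c(OC)c3)[C@H]2COCc2ccccc2)ccc1OCc1ccccc1 | intermediate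
15 | 4-(benzyloxy)-3-methoxybenzaldehyde | COc1cc(C=O)ccc1OCc1ccccc1 | starting material
16 | (Z)-dibutylboron enolate of 14 | COc1cc(C[C@H]2C(=O)O[C@@H](c3ccc(O/C=C(\OB(CCCC)CCCC)N4[C@H](Cc5ccccc5)COC4=O)c(OC)c3)[C@H]2COCc2ccccc2)ccc1OCc1ccccc1 | intermediate
17 | O-dibutylboryl aldolate of 18 | COc1cc(C[C@H]2C(=O)O[C@@H](c3ccc(O[C@@H](C(=O)N4[C@H](Cc5ccccc5)COC4=O)[C@@H](OB(CCCC)CCCC)c4ccc(OCc5ccccc5)c(OC)c4)c(OC)c3)[C@H]2COCc2ccccc2)ccc1OCc1ccccc1 | intermediate
18 | (R)-4-benzyl-3-[(2R,3S)-3-[4-(benzyloxy)-3-methoxyphenyl]-2-(4-{(2R,3R,4R)-4-[4-(benzyloxy)-3-methoxybenzyl]-3-[(benzyloxy)methyl]-5-oxooxolan-2-yl}-2-methoxyphenoxy)-3-hydroxypropanoyl]-1,3-oxazolidin-2-one | COc1cc(C[C@H]2C(=O)O[C@@H](c3ccc(O[C@@H](C(=O)N4[C@H](Cc5ccccc5)COC4=O)[C@@H](O)c4ccc(OCc5ccccc5)c(OC)c4)c(OC)c3)[C@H]2COCc2ccccc2)ccc1OCc1ccccc1 | intermediate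
19 | (1S,2S)-1-[4-(benzyloxy)-3-methoxyphenyl]-2-(4-{(1R,2R,3R)-3-[4-(benzyloxy)-3-methoxybenzyl]-2-[(benzyloxy)methyl]-1,4-dihydroxybutyl}-2-methoxyphenoxy)propane-1,3-diol | COc1cc(C[C@@H](CO)[C@H](COCc2ccccc2)[C@@H](O)c2ccc(O[C@@H](CO)[C@@H](O)c3ccc(OCc4ccccc4)c(OC)c3)c(OC)c2)ccc1OCc1ccccc1 | intermediate
20 | (1S,2S)-1-[4-(benzyloxy)-3-methoxyphenyl]-2-(4-{(2S,3R,4R)-4-[4-(benzyloxy)-3-methoxybenzyl]-3-[(benzyloxy)methyl]oxolan-2-yl}-2-methoxyphenoxy)propane-1,3-diol | COc1cc(C[C@H]2CO[C@H](c3ccc(O[C@@H](CO)[C@@H](O)c4ccc(OCc5ccccc5)c(OC)c4)c(OC)c3)[C@H]2COCc2ccccc2)ccc1OCc1ccccc1 | intermediate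
21 | (1S,2S)-1-(4-hydroxy-3-methoxyphenyl)-2-(4-{(2S,3R,4R)-4-(4-hydroxy-3-methoxybenzyl)-3-(hydroxymethyl)oxolan-2-yl}-2-methoxyphenoxy)propane-1,3-diol | COc1cc(C[C@H]2CO[C@H](c3ccc(O[C@@H](CO)[C@@H](O)c4ccc(O)c(OC)c4)c(OC)c3)[C@H]2CO)ccc1O | target

## Step count and risks

Total step count: 9.
Longest linear sequence: 8 steps (1, 2, 4, 5, 6, 7, 8, 9). Step 3 is a one-step side branch.

**Step 4 (most risky).**
- Allylchromium 9 could lose benzyloxide by 1,4-elimination to a diene.
- The γ-substituent could erode the syn/anti ratio or the ee. The anti isomer carries the wrong C8 and must be removed by chromatography.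

The fallback sets out from 3 (and uses 8) and comes back at 11, which is lactonised to 12 with PPTS as before. It still uses an ester homoenolate equivalent, but a closed, stereospecific and non-reductive one. Acetylation of 3 (Ac2O, DMAP, CH2Cl2) gives methyl 2-[1-acetoxy-2-(benzyloxy)ethyl]prop-2-enoate F1. Borylation with allylic transposition (B2pin2, Pd2(dba)3 2.5 mol %, toluene, 50 °C) gives the configurationally stable methyl (E)-4-(benzyloxy)-2-[(4,4,5,5-tetramethyl-1,3,2-dioxaborolan-2-yl)methyl]but-2-enoate F2, with CH2OBn cis to CH2B. Allylboration of 8 is catalysed by a BINOL phosphoric acid bearing 3,3'-bis(2,4,6-triisopropylphenyl) groups (10 mol %, toluene; enantiomer chosen for Re-face attack). It runs through a chair to the syn O-pinacolboryl ether of 11 F3, which aqueous work-up hydrolyses to 11.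

**Step 5.**
- β-Hydride elimination could compete with protonation.
- Protonation could drift to the more stable 8,8'-trans lactone.

The fallback sets out from 12 (with 13) and comes back at 14. It sets C8' by syn addition of H2 instead of by enolate protonation. Oxidative boron-Heck arylation (Pd(OAc)2 5 mol %, 2,9-dimethyl-1,10-phenanthroline 6 mol %, O2 1 atm, DMF, rt to 50 °C) gives the (E)-α-[4-(benzyloxy)-3-methoxybenzylidene] lactone imide F4. Homogeneous hydrogenation ([Ir(cod)(PCy3)(py)]PF6, H2, CH2Cl2) then delivers hydrogen to the face opposite the cis aryl and CH2OBn groups, leaves the benzyl ethers intact and gives 14.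

**Step 8.**
- The acid could also ionise C7''–OH, scrambling threo and erythro.
- The C7 cation could be captured by ring C to give an aryltetralin.

The fallback sets out from 18 and comes back at 20. It masks the competing benzylic alcohol before the cation chemistry. Silylation (TIPSOTf, 2,6-lutidine, CH2Cl2, 0 °C) gives the C7''-O-triisopropylsilyl ether of 18 F5. LiBH4/MeOH reduction gives the C7''-O-triisopropylsilyl triol F6. The same acid-catalysed ring closure, now with only one ionisable alcohol, gives the C7''-O-triisopropylsilyl ether of 20 F7. TBAF (THF, 0 °C) then returns 20.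

## Further compounds

F1 | step 4 | methyl 2-[1-acetoxy-2-(benzyloxy)ethyl]prop-2-enoate (racemic) | C=C(C(=O)OC)C(OC(C)=O)COCc1ccccc1
F2 | step 4 | methyl (E)-4-(benzyloxy)-2-[(4,4,5,5-tetramethyl-1,3,2-dioxaborolan-2-yl)methyl]but-2-enoate | COC(=O)/C(CB1OC(C)(C)C(C)(C)O1)=C/COCc1ccccc1
F3 | step 4 | syn O-pinacolboryl ether of 11 | C=C(C(=O)OC)[C@H](COCc1ccccc1)[C@@H](OB1OC(C)(C)C(C)(C)O1)c1ccc(OCC(=O)N2[C@H](Cc3ccccc3)COC2=O)c(OC)c1
F4 | step 5 | (E)-α-[4-(benzyloxy)-3-methoxybenzylidene] lactone imide (7R,8R) | COc1cc(/C=C2/C(=O)O[C@@H](c3ccc(OCC(=O)N4[C@H](Cc5ccccc5)COC4=O)c(OC)c3)[C@H]2COCc2ccccc2)ccc1OCc1ccccc1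
F5 | step 8 | C7''-O-triisopropylsilyl ether of 18 | COc1cc(C[C@H]2C(=O)O[C@@H](c3ccc(O[C@@H](C(=O)N4[C@H](Cc5ccccc5)COC4=O)[C@@H](O[Si](C(C)C)(C(C)C)C(C)C)c4ccc(OCc5ccccc5)c(OC)c4)c(OC)c3)[C@H]2COCc2ccccc2)ccc1OCc1ccccc1
F6 | step 8 | C7''-O-triisopropylsilyl triol (7R,8R,8'R,7''S,8''S) | COc1cc(C[C@@H](CO)[C@H](COCc2ccccc2)[C@@H](O)c2ccc(O[C@@H](CO)[C@@H](O[Si](C(C)C)(C(C)C)C(C)C)c3ccc(OCc4ccccc4)c(OC)c3)c(OC)c2)ccc1OCc1ccccc1
F7 | step 8 | C7''-O-triisopropylsilyl ether of 20 | COc1cc(C[C@H]2CO[C@H](c3ccc(O[C@@H](CO)[C@@H](O[Si](C(C)C)(C(C)C)C(C)C)c4ccc(OCc5ccccc5)c(OC)c4)c(OC)c3)[C@H]2COCc2ccccc2)ccc1OCc1ccccc1
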